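The easy step in these flasks is the first one: Sub and Rea join to Prd and come apart again, while other steps act around it. The flasks differ in the Sub charged.

| flask | Sub | Rea | Sub2 | time |
|---|---|---|---|---|
| west | 0.025 M | 0.420 M | 0.210 M | 4.0 h |
| east | 0.080 M | 0.420 M | 0.210 M | 4.0 h |
| south | 0.20 M | 0.420 M | 0.210 M | 4.0 h |
| south-east | 0.60 M | 0.420 M | 0.210 M | 4.0 h |

    Sub + Rea ⇌ Prd (K1 = 2.1 L mol⁻¹, k1 = 0.0028 L mol⁻¹ s⁻¹)
    Sub2 + Rea ⇌ Sid2 (K2 = 3.1 L mol⁻¹, k2 = 2.5 × 10⁻⁴ L mol⁻¹ s⁻¹)
    Rea → Sid (k3 = 1.8 × 10⁻⁷ s⁻¹)
    Sub ⇌ Int (K4 = 0.68, k4 = 1.2 × 10⁻⁴ s⁻¹)
    Rea + Prd → Sid3 (k5 = 1.7 × 10⁻⁴ L mol⁻¹ s⁻¹)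

- "hardly changes" means that all values lie within two and a half points (for a concentration: within two and a half percent of the largest)
- run time (west): 4.0 h

1. [Prd] at the end for west, east, south, south-east, in this order
2. the course of these numbers from the first flask to the last (rises all the way / hardly changes / rises, then falls / falls, then rises / falls all the way)

The quantity to carry is the holding ratio, the equilibrium constant of the first step times the Rea charged, 0.882. While that step is in balance, c(Prd)/c(Sub) equals this ratio times the fraction of Rea left.

Which constants must be known well for west? The first step's rate constant matters little, because its balance half-life at the charge, 0.0767 h, is shorter than the run. The decay of Rea to Sid matters little as well, because its half-life of 45 d is far longer than 4.0 h. Sub and Int balance by their own step alone with a half-life of 0.649 h, so Sub, Prd and Int are reckoned as one pool. To first order Sub2 takes 0.119 M of Rea, leaving 0.301 M. The ratio in west is then 0.633, and Prd's part of the pool is 0.274.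

One percent of error then moves c(Prd) in west by about 0.726 percent through the first equilibrium constant, 0.294 through that of Int, and 0.124 through that of Sub2. The drain to Sid3 is the small thing, computed as a correction: its exponent is 0.202, which is also its weight, and the pool keeps 0.817. This reckoning gives 0.00559 M for west. It stops there, since south-east is charged with more Sub than Rea, and Sub's own take of Rea is no small correction. It expects a rise flatter than the charges.

The forecast gives 0.0054 M, 0.017 M, 0.041 M and 0.102 M, course rises all the way, and of the first step it says “I treated it as a quasi-equilibrium”; for west it stands a little below this reckoning.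

The flasks give 0.00523 M, 0.0162 M, 0.0373 M and 0.0892 M, course rises all the way. In west the relaxation half-life of the first step at the end, 0.0869 h, is shorter than 4.0 h, and the holding ratio times the Rea left, 73%, gives 0.644 against a standing c(Prd)/c(Sub) of 0.631. In south-east, with 37% of the Rea left, the same product gives 0.326, and the flask holds 0.326.

The constants are made up; no experiment stands behind them.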